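The data were generated by integration for substances that don't exist, and the scatter is random.

If the percentage of target were the same at every starting concentration of substrate, the power linking percentage to concentration would be zero; if the percentage grew in step with concentration, that power would be one. Two of us argued over where the new flask stands on this scale.

| flask | substrate | reagent | remark | time |
|---|---|---|---|---|
| grey | 0.14 M | 1.1 equiv | run made earlier |  |
| green | 0.58 M | 1.1 equiv | run made earlier |  |
| flask | 0.29 M | 1.10 equiv |  | 20 h |

| run | time / h | target / % |
|---|---|---|
| grey | 0.333 | 9.2 |
| grey | 1.00 | 18.4 |
| grey | 4.00 | 14.1 |
| grey | 12.0 | 11.8 |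
| green | 0.333 | 27.0 |
| green | 1.00 | 34.2 |
| green | 4.00 | 21.8 |
| green | 12.0 | 16.0 |

(standard deviation of a reading: 1 percentage point)

- time, not beyond 20 h, at which the flask holds most target
- the amount of target, in percent of the substrate charged, at that time

- a reading or a percentage of target counts all its forms, free or not

Both of us started from the readings at 1.00 h, the highest in each run: 18.4% in grey and 34.2% in green.

The first held that the percentage climbs evenly with concentration, on a straight line between the two runs, and expected 23.8% in the flask.

The second held that, at the same equivalents of reagent, equal factors of concentration give equal factors of percentage. The power n that turns the concentration ratio of green to grey into their percentage ratio comes to 0.436; this is the concentration exponent, the usual log-log slope. The flask has 2.07 times the concentration of grey, so this view expected 25.3%. The two figures stand 1.5 percentage points apart, against a scatter of 1 point per reading.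

The forecast takes the second side, placing the flask “about halfway between them on a log scale”. It uses its own estimated peaks of 19 and 35 percent, so its figure differs from the second's: 26% (23% to 29%) at 1 h (0.6 h to 1.6 h).

The flask holds most target at 1.23 h, with 25.7%. That is 0.40 points above the second's figure and 1.9 points above the first's, so the second view wins here. The straight line holds at the charges of grey and green, through whose readings it is drawn, as the second view's curve does.

    target → over-reaction product (k = 2.10 × 10⁻⁷ s⁻¹)
    crystals ⇌ target, rate k2*(cs2 - [target]) while solid is left; crystals form when [target] > cs2 (solubility = 0.190 M, k = 0.00530 s⁻¹)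
    substrate + reagent ⇌ isomer of the product A (K = 8.60 L mol⁻¹, k = 2.40 × 10⁻⁴ L mol⁻¹ s⁻¹)
    substrate + reagent ⇌ target (K = 3.30 L mol⁻¹, k = 6.90 × 10⁻⁴ L mol⁻¹ s⁻¹)
    target ⇌ isomer of the product B (K = 1.30, k = 6.30 × 10⁻⁵ s⁻¹)

A further flask, charged with 0.17 M of substrate and otherwise like this one, has 1.21 times the concentration of grey. With the same n, the grey reading becomes 20.0%, and that flask reaches 19.9%.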